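**Strategy.** Everything rests on reading C4 of the middle, 5-deoxy flavan unit as an aldehyde carbon in disguise: it lies between C4a of that unit's resorcinol-type ring A (para to O7) and C8 of the phloroglucinol ring of the lower catechin. The key step treats an acyclic α-benzyloxy-β-aryloxy aldehyde, whose aryl ether ring already carries the complete upper epicatechin unit at the future C8, with a Lewis acid and benzylated catechin: Friedel–Crafts hydroxyalkylation closes ring C through the C4–C4a bond and the resulting flavanyl cation is captured by catechin C8, which sets C4. Both 2,3-cis three-carbon chains derive from one anti-alkoxyallylation product.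

Key step: step 11

Remark: the target is read as epicatechin-(4β→8)-epifisetinidol-(4β→8)-catechin, units (2R,3R,4R), (2R,3R,4R) and (2R,3S), with 4β meaning trans to O3. A flavanyl cation would attack a 5-deoxy ring A at C6 and not at C8, so the upper-to-middle bond is made through a 2,6-dialkoxyphenyllithium and the upper pyran ring is closed de novo.

Step 1
Reactants: 1 benzyl propargyl ether
Product: 2 (E)-2-[3-(benzyloxy)prop-1-en-1-yl]-4,4,5,5-tetramethyl-1,3,2-dioxaborolane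
Conditions: HBpin (1.1 equiv), Cp2Zr(H)Cl (5 mol %), Et3N (10 mol %), neat, 60 °C
Reagents that add atoms: pinacolborane, [H]B1OC(C)(C)C(C)(C)O1
Why: Zirconocene hydride-catalysed hydroboration of a terminal alkyne adds H and B syn and anti-Markovnikov, which should give the (E)-alkenylboronate.

Step 2
Reactants: 2 (E)-2-[3-(benzyloxy)prop-1-en-1-yl]-4,4,5,5-tetramethyl-1,3,2-dioxaborolane; 3 3,4-bis(benzyloxy)benzaldehyde
Product: 5 (1S,2R)-2-(benzyloxy)-1-[3,4-bis(benzyloxy)phenyl]but-3-en-1-ol, via allylboronate 4 (not isolated)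
Conditions: [Ir(cod)(PPh2Me)2]PF6 (2 mol %, H2-activated), THF, rt; then toluene, 3, (R)-TRIP [(R)-3,3′-bis(2,4,6-triisopropylphenyl)-1,1′-binaphthyl-2,2′-diyl hydrogen phosphate] (5 mol %), 4 Å MS, −30 °C; aq. NaHCO3
Reagents that add atoms: none
Why: Iridium hydride-catalysed olefin transposition moves the double bond into conjugation with oxygen to give the (E)-γ-benzyloxyallylboronate, and the chiral phosphoric acid-catalysed allylboration then passes through a closed chair transition state with the aldehyde aryl group and the (E)-benzyloxy group equatorial (anti 1,2-relationship) while the (R)-acid is expected to direct attack to the Re face of the aldehyde, which sets C1 as S and C2 as R.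

Step 3
Reactants: 5 (1S,2R)-2-(benzyloxy)-1-[3,4-bis(benzyloxy)phenyl]but-3-en-1-ol; 6 3,5-bis(benzyloxy)phenol
Product: 7 1,3-bis(benzyloxy)-5-{[(1R,2R)-2-(benzyloxy)-1-[3,4-bis(benzyloxy)phenyl]but-3-en-1-yl]oxy}benzene
Conditions: PPh3, DIAD, toluene, 0 °C → rt
Reagents that add atoms: none
Why: Mitsunobu etherification, in which the phenoxide displaces the alkoxyphosphonium group by SN2 with inversion at the benzylic carbon (S to R), should turn the anti alcohol into the syn aryl ether that a 2,3-cis flavan needs, ionisation being disfavoured by the vicinal benzyloxy group.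

Step 4
Reactants: 7 1,3-bis(benzyloxy)-5-{[(1R,2R)-2-(benzyloxy)-1-[3,4-bis(benzyloxy)phenyl]but-3-en-1-yl]oxy}benzene
Product: 9 (2S,3R)-2-(benzyloxy)-3-[3,4-bis(benzyloxy)phenyl]-3-[3,5-bis(benzyloxy)phenoxy]propanal, via diol 8 (not isolated)
Conditions: OsO4 (2 mol %), NaIO4 (4 equiv), 2,6-lutidine, dioxane/H2O (3:1), rt
Reagents that add atoms: osmium tetroxide, O=[Os](=O)(=O)=O (catalytic oxygen carrier); sodium periodate, [Na+].[O-]I(=O)(=O)=O
Why: Lemieux–Johnson oxidation (catalytic dihydroxylation of the only alkene, then periodate glycol cleavage) should unmask the aldehyde under buffered, nearly neutral conditions that leave the α-stereocentre and the β-aryloxy group untouched.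

Step 5
Reactants: 10 2-bromoresorcinol (2-bromobenzene-1,3-diol)
Product: 11 3-(benzyloxy)-2-bromophenol
Conditions: BnBr (1.0 equiv), K2CO3, acetone, reflux
Reagents that add atoms: benzyl bromide, BrCc1ccccc1
Why: Williamson etherification with one equivalent of benzyl bromide should give mainly the mono-ether, which is separated by chromatography from the bis-ether and recovered diol.

Step 6
Reactants: 5 (1S,2R)-2-(benzyloxy)-1-[3,4-bis(benzyloxy)phenyl]but-3-en-1-ol; 11 3-(benzyloxy)-2-bromophenol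
Product: 12 1-(benzyloxy)-2-bromo-3-{[(1R,2R)-2-(benzyloxy)-1-[3,4-bis(benzyloxy)phenyl]but-3-en-1-yl]oxy}benzene
Conditions: PPh3, DIAD, toluene, 0 °C → rt
Reagents that add atoms: none
Why: Mitsunobu etherification with the acidic ortho-bromophenol should proceed by SN2 with inversion at the benzylic carbon, giving the (1R,2R) syn ether that carries the future ring A of the middle unit with bromine at the future C8.

Step 7
Reactants: 12 1-(benzyloxy)-2-bromo-3-{[(1R,2R)-2-(benzyloxy)-1-[3,4-bis(benzyloxy)phenyl]but-3-en-1-yl]oxy}benzene; 9 (2S,3R)-2-(benzyloxy)-3-[3,4-bis(benzyloxy)phenyl]-3-[3,5-bis(benzyloxy)phenoxy]propanal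
Product: 14 (1RS,2R,3R)-2-(benzyloxy)-1-{2-(benzyloxy)-6-{[(1R,2R)-2-(benzyloxy)-1-[3,4-bis(benzyloxy)phenyl]but-3-en-1-yl]oxy}phenyl}-3-[3,4-bis(benzyloxy)phenyl]-3-[3,5-bis(benzyloxy)phenoxy]propan-1-ol, via aryllithium 13 (not isolated)
Conditions: t-BuLi (2.1 equiv), THF, −78 °C; then 9, −78 °C; then H2O
Reagents that add atoms: none
Why: Bromine–lithium exchange is faster at −78 °C than deprotonation of any C–H bond, and 1,2-addition of the 2,6-dialkoxyphenyllithium to the aldehyde forms the bond between the future C4 of the upper unit and C8 of the middle unit at the carbon between the two oxygens, the new carbinol centre being left uncontrolled because it is ionised in step 8.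

Step 8
Reactants: 14 (1RS,2R,3R)-2-(benzyloxy)-1-{2-(benzyloxy)-6-{[(1R,2R)-2-(benzyloxy)-1-[3,4-bis(benzyloxy)phenyl]but-3-en-1-yl]oxy}phenyl}-3-[3,4-bis(benzyloxy)phenyl]-3-[3,5-bis(benzyloxy)phenoxy]propan-1-ol
Product: 15 (2R,3R)-3,5,7-tris(benzyloxy)-2-[3,4-bis(benzyloxy)phenyl]-4β-{2-(benzyloxy)-6-{[(1R,2R)-2-(benzyloxy)-1-[3,4-bis(benzyloxy)phenyl]but-3-en-1-yl]oxy}phenyl}chromane (2,3-cis-3,4-trans)
Conditions: BF3·OEt2 (0.2 equiv), CH2Cl2 (0.01 M), −78 → −40 °C
Reagents that add atoms: none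
Why: Acid ionises the benzylic alcohol to a cation stabilised by the two ortho oxygens, and Friedel–Crafts cyclialkylation by the 3,5-bis(benzyloxy)phenoxy ring at its ortho carbon (activated by three oxygens, six-membered ring) should close the upper pyran, the bulky aryl group at C4 taking the pseudo-axial position trans to the C3 benzyloxy group to avoid peri strain with the C5 benzyloxy group, which sets C4 as 4β.

Step 9
Reactants: 15 (2R,3R)-3,5,7-tris(benzyloxy)-2-[3,4-bis(benzyloxy)phenyl]-4β-{2-(benzyloxy)-6-{[(1R,2R)-2-(benzyloxy)-1-[3,4-bis(benzyloxy)phenyl]but-3-en-1-yl]oxy}phenyl}chromane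
Product: 17 (2S,3R)-2-(benzyloxy)-3-[3,4-bis(benzyloxy)phenyl]-3-{3-(benzyloxy)-2-[(2R,3R)-3,5,7-tris(benzyloxy)-2-[3,4-bis(benzyloxy)phenyl]chroman-4β-yl]phenoxy}propanal, via diol 16 (not isolated)
Conditions: OsO4 (2 mol %), NaIO4 (4 equiv), 2,6-lutidine, dioxane/H2O (3:1), rt
Reagents that add atoms: osmium tetroxide, O=[Os](=O)(=O)=O (catalytic oxygen carrier); sodium periodate, [Na+].[O-]I(=O)(=O)=O
Why: Lemieux–Johnson oxidation of the only alkene should give the aldehyde under buffered conditions, and it is used at once in step 11 so that the α-stereocentre is not epimerised.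

Step 10
Reactants: 18 (+)-catechin
Product: 19 5,7,3′,4′-tetra-O-benzylcatechin [(2R,3S)-5,7-bis(benzyloxy)-2-[3,4-bis(benzyloxy)phenyl]chroman-3-ol]
Conditions: BnBr (4.4 equiv), K2CO3, DMF, 0 °C → rt
Reagents that add atoms: benzyl bromide, BrCc1ccccc1
Why: Williamson etherification benzylates the four phenols, while the secondary alcohol is not deprotonated by carbonate and stays free and C2 is not epimerised.

Step 11
Reactants: 17 (2S,3R)-2-(benzyloxy)-3-[3,4-bis(benzyloxy)phenyl]-3-{3-(benzyloxy)-2-[(2R,3R)-3,5,7-tris(benzyloxy)-2-[3,4-bis(benzyloxy)phenyl]chroman-4β-yl]phenoxy}propanal; 19 5,7,3′,4′-tetra-O-benzylcatechin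
Product: 21 3,5,7,3′,4′-penta-O-benzylepicatechin-(4β→8)-3,7,3′,4′-tetra-O-benzylepifisetinidol-(4β→8)-5,7,3′,4′-tetra-O-benzylcatechin, via flavan-4-ol 20 (not isolated)
Conditions: 17 (0.02 M), 19 (4 equiv), TMSOTf (0.3 equiv), 4 Å MS, CH2Cl2, −78 → −30 °C
Reagents that add atoms: none
Why: TMSOTf activates the aldehyde, and C4a of the resorcinol-type ring A (the only free carbon ortho to the ether oxygen, para to the benzyloxy group) attacks it in an intramolecular Friedel–Crafts hydroxyalkylation that forms the C4–C4a bond and gives flavan-4-ol 20 (as its silyl ether), which ionises at once to the flavan-4-yl cation, a para-quinone-methide-type oxocarbenium ion that is captured by C8 of 19 to form the interflavan bond. The closest known reaction types are the one-pot Friedel–Crafts hydroxyalkylation/alkylation of aryl-tethered aldehydes with an external arene (cyclialkylation to 1-aryltetralins and 9-arylfluorenes) and the Lewis acid-mediated 4→8 coupling of C4-oxygenated flavan-3-ol benzyl ethers with benzylated catechin. Ring C of the middle unit closes in the 6-exo-trig mode, with an arene carbon as nucleophile and the carbonyl oxygen exocyclic. C2 and C3 of the new ring are carried over unchanged from 17, and C4 is set in the capture step by the pseudo-axial C3 benzyloxy group of the half-chair cation, which directs 19 to the opposite face and should give the 3,4-trans (4β) linkage that 2,3-cis flavanyl cations are known to give. The step needs site selectivity on ring A, secured by the single free ortho position and by the slower five-ring alternative through the catechol ring, C8 over C6 selectivity in 19, which benzylated catechin shows, and suppression of capture by the phloroglucinol-type ring of a second molecule of 17, secured by the fourfold excess of 19 and the dilution of 17. Should 19 add to the aldehyde first, the derived diarylmethyl cation closes the same ring through C4a and converges on 21.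

Step 12
Reactants: 21 3,5,7,3′,4′-penta-O-benzylepicatechin-(4β→8)-3,7,3′,4′-tetra-O-benzylepifisetinidol-(4β→8)-5,7,3′,4′-tetra-O-benzylcatechin
Product: 22 epicatechin-(4β→8)-epifisetinidol-(4β→8)-catechin (CNP0270097.1)
Conditions: H2 (1 atm), Pd(OH)2/C, THF/MeOH/H2O, rt
Reagents that add atoms: none
Why: Hydrogenolysis should cleave the thirteen benzyl ethers under neutral conditions, under which the cyclic benzylic C2–O1 bonds and the acid-labile interflavan bonds of benzylated proanthocyanidins are known to persist.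

Compound list

1 | benzyl propargyl ether | C#CCOCc1ccccc1 | starting material
2 | (E)-2-[3-(benzyloxy)prop-1-en-1-yl]-4,4,5,5-tetramethyl-1,3,2-dioxaborolane | B1(/C=C/COCc2ccccc2)OC(C)(C)C(C)(C)O1 | intermediate
3 | 3,4-bis(benzyloxy)benzaldehyde | O=Cc1ccc(OCc2ccccc2)c(OCc2ccccc2)c1 | starting material
4 | (E)-2-[3-(benzyloxy)prop-2-en-1-yl]-4,4,5,5-tetramethyl-1,3,2-dioxaborolane (not isolated) | B1(C/C=C/OCc2ccccc2)OC(C)(C)C(C)(C)O1 | intermediate
5 | (1S,2R)-2-(benzyloxy)-1-[3,4-bis(benzyloxy)phenyl]but-3-en-1-ol (anti) | O[C@@H](c1ccc(OCc2ccccc2)c(OCc2ccccc2)c1)[C@H](OCc1ccccc1)C=C | intermediate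
6 | 3,5-bis(benzyloxy)phenol | Oc1cc(OCc2ccccc2)cc(OCc2ccccc2)c1 | starting material
7 | 1,3-bis(benzyloxy)-5-{[(1R,2R)-2-(benzyloxy)-1-[3,4-bis(benzyloxy)phenyl]but-3-en-1-yl]oxy}benzene | c1c(OCc3ccccc3)cc(OCc3ccccc3)cc1O[C@H](c1ccc(OCc3ccccc3)c(OCc3ccccc3)c1)[C@H](OCc3ccccc3)C=C | intermediate
8 | (2RS,3R,4R)-3-(benzyloxy)-4-[3,4-bis(benzyloxy)phenyl]-4-[3,5-bis(benzyloxy)phenoxy]butane-1,2-diol (not isolated) | c1c(OCc3ccccc3)cc(OCc3ccccc3)cc1O[C@H](c1ccc(OCc3ccccc3)c(OCc3ccccc3)c1)[C@H](OCc3ccccc3)C(O)CO | intermediate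
9 | (2S,3R)-2-(benzyloxy)-3-[3,4-bis(benzyloxy)phenyl]-3-[3,5-bis(benzyloxy)phenoxy]propanal | c1c(OCc3ccccc3)cc(OCc3ccccc3)cc1O[C@H](c1ccc(OCc3ccccc3)c(OCc3ccccc3)c1)[C@H](OCc3ccccc3)C=O | intermediate
10 | 2-bromoresorcinol | Oc1cccc(O)c1Br | starting material
11 | 3-(benzyloxy)-2-bromophenol | Oc1cccc(OCc2ccccc2)c1Br | intermediate
12 | 1-(benzyloxy)-2-bromo-3-{[(1R,2R)-2-(benzyloxy)-1-[3,4-bis(benzyloxy)phenyl]but-3-en-1-yl]oxy}benzene | Brc1c(OCc3ccccc3)cccc1O[C@H](c1ccc(OCc3ccccc3)c(OCc3ccccc3)c1)[C@H](OCc3ccccc3)C=C | intermediate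
13 | {2-(benzyloxy)-6-{[(1R,2R)-2-(benzyloxy)-1-[3,4-bis(benzyloxy)phenyl]but-3-en-1-yl]oxy}phenyl}lithium (not isolated) | [Li]c1c(OCc3ccccc3)cccc1O[C@H](c1ccc(OCc3ccccc3)c(OCc3ccccc3)c1)[C@H](OCc3ccccc3)C=C | intermediate
14 | (1RS,2R,3R)-2-(benzyloxy)-1-{2-(benzyloxy)-6-{[(1R,2R)-2-(benzyloxy)-1-[3,4-bis(benzyloxy)phenyl]but-3-en-1-yl]oxy}phenyl}-3-[3,4-bis(benzyloxy)phenyl]-3-[3,5-bis(benzyloxy)phenoxy]propan-1-ol | c1c(OCc3ccccc3)cc(OCc3ccccc3)cc1O[C@H](c1ccc(OCc3ccccc3)c(OCc3ccccc3)c1)[C@H](OCc3ccccc3)C(O)c1c(OCc3ccccc3)cccc1O[C@H](c1ccc(OCc3ccccc3)c(OCc3ccccc3)c1)[C@H](OCc3ccccc3)C=C | intermediate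
15 | (2R,3R)-3,5,7-tris(benzyloxy)-2-[3,4-bis(benzyloxy)phenyl]-4β-{2-(benzyloxy)-6-{[(1R,2R)-2-(benzyloxy)-1-[3,4-bis(benzyloxy)phenyl]but-3-en-1-yl]oxy}phenyl}chromane | c3ccccc3COc1cc(OCc3ccccc3)c2c(c1)O[C@H](c1ccc(OCc3ccccc3)c(OCc3ccccc3)c1)[C@H](OCc3ccccc3)[C@H]2c1c(OCc3ccccc3)cccc1O[C@H](c1ccc(OCc3ccccc3)c(OCc3ccccc3)c1)[C@H](OCc3ccccc3)C=C | intermediate
16 | (2RS,3R,4R)-3-(benzyloxy)-4-[3,4-bis(benzyloxy)phenyl]-4-{3-(benzyloxy)-2-[(2R,3R)-3,5,7-tris(benzyloxy)-2-[3,4-bis(benzyloxy)phenyl]chroman-4β-yl]phenoxy}butane-1,2-diol (not isolated) | c3ccccc3COc1cc(OCc3ccccc3)c2c(c1)O[C@H](c1ccc(OCc3ccccc3)c(OCc3ccccc3)c1)[C@H](OCc3ccccc3)[C@H]2c1c(OCc3ccccc3)cccc1O[C@H](c1ccc(OCc3ccccc3)c(OCc3ccccc3)c1)[C@H](OCc3ccccc3)C(O)CO | intermediate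
17 | (2S,3R)-2-(benzyloxy)-3-[3,4-bis(benzyloxy)phenyl]-3-{3-(benzyloxy)-2-[(2R,3R)-3,5,7-tris(benzyloxy)-2-[3,4-bis(benzyloxy)phenyl]chroman-4β-yl]phenoxy}propanal | c3ccccc3COc1cc(OCc3ccccc3)c2c(c1)O[C@H](c1ccc(OCc3ccccc3)c(OCc3ccccc3)c1)[C@H](OCc3ccccc3)[C@H]2c1c(OCc3ccccc3)cccc1O[C@H](c1ccc(OCc3ccccc3)c(OCc3ccccc3)c1)[C@H](OCc3ccccc3)C=O | intermediate
18 | (+)-catechin, (2R,3S)-2-(3,4-dihydroxyphenyl)chromane-3,5,7-triol | Oc1cc(O)c2c(c1)O[C@H](c1ccc(O)c(O)c1)[C@@H](O)C2 | starting material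
19 | 5,7,3′,4′-tetra-O-benzylcatechin, (2R,3S)-5,7-bis(benzyloxy)-2-[3,4-bis(benzyloxy)phenyl]chroman-3-ol | c3ccccc3COc1cc(OCc3ccccc3)c2c(c1)O[C@H](c1ccc(OCc3ccccc3)c(OCc3ccccc3)c1)[C@@H](O)C2 | intermediate
20 | (2R,3R,4RS)-3,7-bis(benzyloxy)-2-[3,4-bis(benzyloxy)phenyl]-8-[(2R,3R)-3,5,7-tris(benzyloxy)-2-[3,4-bis(benzyloxy)phenyl]chroman-4β-yl]chroman-4-ol (not isolated, both C4 epimers) | c3ccccc3COc1cc(OCc3ccccc3)c2c(c1)O[C@H](c1ccc(OCc3ccccc3)c(OCc3ccccc3)c1)[C@H](OCc3ccccc3)[C@H]2c1c(OCc3ccccc3)ccc2c1O[C@H](c1ccc(OCc3ccccc3)c(OCc3ccccc3)c1)[C@H](OCc3ccccc3)C2O | intermediate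
21 | 3,5,7,3′,4′-penta-O-benzylepicatechin-(4β→8)-3,7,3′,4′-tetra-O-benzylepifisetinidol-(4β→8)-5,7,3′,4′-tetra-O-benzylcatechin (thirteen benzyl ethers, O3 of the lower unit free) | c3ccccc3COc1cc(OCc3ccccc3)c2c(c1)O[C@H](c1ccc(OCc3ccccc3)c(OCc3ccccc3)c1)[C@H](OCc3ccccc3)[C@H]2c1c(OCc3ccccc3)ccc2c1O[C@H](c1ccc(OCc3ccccc3)c(OCc3ccccc3)c1)[C@H](OCc3ccccc3)[C@H]2c1c(OCc3ccccc3)cc(OCc3ccccc3)c2c1O[C@H](c1ccc(OCc3ccccc3)c(OCc3ccccc3)c1)[C@@H](O)C2 | intermediate
22 | epicatechin-(4β→8)-epifisetinidol-(4β→8)-catechin, upper and middle units (2R,3R,4R), lower unit (2R,3S) | Oc1cc(O)c2c(c1)O[C@H](c1ccc(O)c(O)c1)[C@H](O)[C@H]2c1c(O)ccc2c1O[C@H](c1ccc(O)c(O)c1)[C@H](O)[C@H]2c1c(O)cc(O)c2c1O[C@H](c1ccc(O)c(O)c1)[C@@H](O)C2 | target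

Total step count: 12. Longest linear sequence: 9 steps (1, 2, 3, 4, 7, 8, 9, 11, 12).

Steps most likely to fail

Step 11 (key step). The flavanyl cation, or the open-chain benzylic cation, may be captured by ring A of the upper unit of a second molecule (oligomerisation), or the activated aldehyde may lose the β-aryloxy group or fragment before the ring closes. The fallback sets out from 19 and 17 and comes back to the route at 22. Bromination of 19 at C8 with NBS (CH2Cl2, −78 °C → rt) gives (2R,3S)-5,7-bis(benzyloxy)-2-[3,4-bis(benzyloxy)phenyl]-8-bromochroman-3-ol F1, and NaH/BnBr (DMF) protects O3 to give (2R,3S)-3,5,7-tris(benzyloxy)-2-[3,4-bis(benzyloxy)phenyl]-8-bromochromane F2. Bromine–lithium exchange (t-BuLi, THF, −78 °C) gives the 8-lithio compound F3, which adds to aldehyde 17 to give the diarylmethanol F4, so that the interflavan bond is in place and regiochemically defined before any cation is formed. Catalytic BF3·OEt2 (CH2Cl2, −78 → −40 °C) then ionises F4, and ring A of the middle unit closes the pyran through C4a in a separate cyclialkylation, giving the tetradeca-O-benzyl trimer F5. Hydrogenolysis (H2, Pd(OH)2/C) of F5 gives 22.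

Step 7. A proton may pass from the ether methine (benzylic and α to oxygen) to the neighbouring aryllithium, followed by rearrangement or elimination, and the hindered aryllithium may enolise aldehyde 9 instead of adding to it. The fallback sets out from 9 and comes back to the route at 15; it changes the order of events so that the aryllithium carries no such methine. Commercial 3-(benzyloxy)phenol is converted (MOMCl, i-Pr2NEt) into 1-(benzyloxy)-3-(methoxymethoxy)benzene F6. Directed ortho-lithiation between the two oxygens (n-BuLi, THF, 0 °C) gives [2-(benzyloxy)-6-(methoxymethoxy)phenyl]lithium F7, which after transmetalation with CeCl3 adds to 9 to give the carbinol F8. Cyclialkylation as in step 8 (cat. BF3·OEt2) gives the 4β-arylchromane F9. The aryl methoxymethyl ether is cleaved under nearly neutral conditions (TMSOTf, 2,2′-bipyridyl, then H2O) to give the phenol F10, and Mitsunobu etherification of F10 with alcohol 5 (PPh3, DIAD) gives 15.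

Step 6 (the same concern holds for step 3). Partial ionisation at the electron-rich benzylic carbon during the Mitsunobu reaction may erode configurational purity at the ether carbon and cause C-alkylation of the phenol or elimination. The fallback sets out from 11 and comes back to the route at 12; it forms the aryl ether by carbene O–H insertion, which needs no leaving group at the benzylic carbon. Diazo transfer (p-acetamidobenzenesulfonyl azide, DBU) to commercial methyl [3,4-bis(benzyloxy)phenyl]acetate gives methyl 2-[3,4-bis(benzyloxy)phenyl]-2-diazoacetate F11. Copper-catalysed enantioselective O–H insertion into phenol 11 (CuCl, NaB[3,5-(CF3)2C6H3]4, chiral spiro-bisoxazoline ligand) gives methyl (R)-2-[3-(benzyloxy)-2-bromophenoxy]-2-[3,4-bis(benzyloxy)phenyl]acetate F12. Reduction with i-Bu2AlH at −78 °C gives (R)-2-[3-(benzyloxy)-2-bromophenoxy]-2-[3,4-bis(benzyloxy)phenyl]acetaldehyde F13, which is not isolated; CH2=CHMgBr added to the same flask should give, by chelation-controlled addition, (1R,2R)-1-[3-(benzyloxy)-2-bromophenoxy]-1-[3,4-bis(benzyloxy)phenyl]but-3-en-2-ol F14. Benzylation of F14 (NaH, BnBr) gives 12.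

Further compounds

F1 | step 11 | (2R,3S)-5,7-bis(benzyloxy)-2-[3,4-bis(benzyloxy)phenyl]-8-bromochroman-3-ol | c3ccccc3COc1cc(OCc3ccccc3)c2c(c1Br)O[C@H](c1ccc(OCc3ccccc3)c(OCc3ccccc3)c1)[C@@H](O)C2
F2 | step 11 | (2R,3S)-3,5,7-tris(benzyloxy)-2-[3,4-bis(benzyloxy)phenyl]-8-bromochromane | c3ccccc3COc1cc(OCc3ccccc3)c2c(c1Br)O[C@H](c1ccc(OCc3ccccc3)c(OCc3ccccc3)c1)[C@@H](OCc3ccccc3)C2
F3 | step 11 | {(2R,3S)-3,5,7-tris(benzyloxy)-2-[3,4-bis(benzyloxy)phenyl]chroman-8-yl}lithium | c3ccccc3COc1cc(OCc3ccccc3)c2c(c1[Li])O[C@H](c1ccc(OCc3ccccc3)c(OCc3ccccc3)c1)[C@@H](OCc3ccccc3)C2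
F4 | step 11 | diarylmethanol from F3 and 17 (both epimers at the carbinol carbon), open-chain precursor of the middle ring | c3ccccc3COc1cc(OCc3ccccc3)c2c(c1)O[C@H](c1ccc(OCc3ccccc3)c(OCc3ccccc3)c1)[C@H](OCc3ccccc3)[C@H]2c1c(OCc3ccccc3)cccc1O[C@H](c1ccc(OCc3ccccc3)c(OCc3ccccc3)c1)[C@H](OCc3ccccc3)C(O)c1c(OCc3ccccc3)cc(OCc3ccccc3)c2c1O[C@H](c1ccc(OCc3ccccc3)c(OCc3ccccc3)c1)[C@@H](OCc3ccccc3)C2
F5 | step 11 | tetradeca-O-benzyl trimer (21 with O3 of the lower unit benzylated) | c3ccccc3COc1cc(OCc3ccccc3)c2c(c1)O[C@H](c1ccc(OCc3ccccc3)c(OCc3ccccc3)c1)[C@H](OCc3ccccc3)[C@H]2c1c(OCc3ccccc3)ccc2c1O[C@H](c1ccc(OCc3ccccc3)c(OCc3ccccc3)c1)[C@H](OCc3ccccc3)[C@H]2c1c(OCc3ccccc3)cc(OCc3ccccc3)c2c1O[C@H](c1ccc(OCc3ccccc3)c(OCc3ccccc3)c1)[C@@H](OCc3ccccc3)C2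
F6 | step 7 | 1-(benzyloxy)-3-(methoxymethoxy)benzene | COCOc1cccc(OCc2ccccc2)c1
F7 | step 7 | [2-(benzyloxy)-6-(methoxymethoxy)phenyl]lithium | COCOc1cccc(OCc2ccccc2)c1[Li]
F8 | step 7 | (1RS,2R,3R)-2-(benzyloxy)-1-[2-(benzyloxy)-6-(methoxymethoxy)phenyl]-3-[3,4-bis(benzyloxy)phenyl]-3-[3,5-bis(benzyloxy)phenoxy]propan-1-ol | c1c(OCc3ccccc3)cc(OCc3ccccc3)cc1O[C@H](c1ccc(OCc3ccccc3)c(OCc3ccccc3)c1)[C@H](OCc3ccccc3)C(O)c1c(OCc3ccccc3)cccc1OCOC
F9 | step 7 | (2R,3R)-3,5,7-tris(benzyloxy)-2-[3,4-bis(benzyloxy)phenyl]-4β-[2-(benzyloxy)-6-(methoxymethoxy)phenyl]chromane | c3ccccc3COc1cc(OCc3ccccc3)c2c(c1)O[C@H](c1ccc(OCc3ccccc3)c(OCc3ccccc3)c1)[C@H](OCc3ccccc3)[C@H]2c1c(OCc3ccccc3)cccc1OCOC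
F10 | step 7 | 3-(benzyloxy)-2-{(2R,3R)-3,5,7-tris(benzyloxy)-2-[3,4-bis(benzyloxy)phenyl]chroman-4β-yl}phenol | c3ccccc3COc1cc(OCc3ccccc3)c2c(c1)O[C@H](c1ccc(OCc3ccccc3)c(OCc3ccccc3)c1)[C@H](OCc3ccccc3)[C@H]2c1c(OCc3ccccc3)cccc1O
F11 | step 6 | methyl 2-[3,4-bis(benzyloxy)phenyl]-2-diazoacetate | COC(=O)C(=[N+]=[N-])c1ccc(OCc2ccccc2)c(OCc2ccccc2)c1
F12 | step 6 | methyl (R)-2-[3-(benzyloxy)-2-bromophenoxy]-2-[3,4-bis(benzyloxy)phenyl]acetate | Brc1c(OCc3ccccc3)cccc1O[C@H](c1ccc(OCc3ccccc3)c(OCc3ccccc3)c1)C(=O)OC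
F13 | step 6 | (R)-2-[3-(benzyloxy)-2-bromophenoxy]-2-[3,4-bis(benzyloxy)phenyl]acetaldehyde | Brc1c(OCc3ccccc3)cccc1O[C@H](c1ccc(OCc3ccccc3)c(OCc3ccccc3)c1)C=O
F14 | step 6 | (1R,2R)-1-[3-(benzyloxy)-2-bromophenoxy]-1-[3,4-bis(benzyloxy)phenyl]but-3-en-2-ol | Brc1c(OCc3ccccc3)cccc1O[C@H](c1ccc(OCc3ccccc3)c(OCc3ccccc3)c1)[C@H](O)C=C
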